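**Retrosynthetic overview**

1. Target ⇐ silyl/acetate exchange and C19 desilylation of the bicyclo[3.2.1]octenone; C15 ketone ⇐ allylic alcohol.
2. Ring D ⇐ 5-exo-dig cyclization of a C13 radical (from a phenyl selenide) onto a C8 propargylic carbinol, itself from a lactone-enolate aldol with propynal.
3. Key step: C9–C10 bond and spiro δ-lactone ⇐ Ti(III) opening of an A-ring spiro-epoxide to the tertiary C10 radical and Giese addition to a preformed ring-C cyclohexenoate, setting C10 and C9 in one step.
4. Ring A ⇐ catalytic asymmetric Diels–Alder (2-siloxydiene + methacrolein; sets C4/C5), then α-methylenation, Luche reduction and epoxidation; ring C acceptor ⇐ Barbier allylation/RCM.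
5. Ring order: A (Diels–Alder) and C (RCM) separately → lactone ring (key radical coupling) → D (radical cyclization).

Atom labels C1–C20 follow ent-kaurane numbering of the target. Assumption: the (R)-oxazaborolidinium antipode is taken to give the required (4R) adduct by Corey's model (otherwise use the (S)-catalyst). The epoxide carbon of 10, C13 in 13–18, C8 in 16 and C15 in 18/19 are inconsequential mixtures that are erased later.

**Route**

Step 1
Reactants: 1 methyl vinyl ketone; 2 allyl alcohol TBS ether
Product: 3 (E)-5-(TBSO)pent-3-en-2-one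
Conditions: Grubbs II (2.5 mol %), CH2Cl2, 40 °C
Reagents that add atoms: none
Why: Olefin cross-metathesis of a type-I allyl ether with an electron-poor enone gives the E-enone selectively.

Step 2
Reactants: 3
Product: 4 (E)-2,5-bis(TBSO)penta-1,3-diene
Conditions: TBSOTf, Et3N, Et2O, 0 °C
Reagents that add atoms: TBSOTf, CC(C)(C)[Si](C)(C)OS(=O)(=O)C(F)(F)F
Why: Kinetic soft enolization of the methyl ketone gives the cross-conjugated 2-siloxydiene.

Step 3
Reactants: 4; 5 methacrolein
Product: 6 (1R,2S)-4-(TBSO)-2-(TBSOCH2)-1-methylcyclohex-3-ene-1-carbaldehyde (CHO cis to CH2OTBS; these carbons are C4 and C5)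
Conditions: (R)-o-tolyl-oxazaborolidinium triflimide (10 mol %), CH2Cl2, −78 → −40 °C
Reagents that add atoms: none
Why: Corey cationic-oxazaborolidine Diels–Alder; the 2-siloxy ("para") and 1-alkyl ("ortho") effects reinforce the regiochemistry, the CHO-endo transition state with the E-diene puts C19 cis to C6, and the catalyst sets the absolute configuration of the C4 quaternary centre.

Step 4
Reactants: 6
Product: 7 (1R,2R)-2-(TBSOCH2)-1-methyl-3-methylene-4-oxocyclohexane-1-carbaldehyde
Conditions: Me2N=CH2+ I−, CH2Cl2, rt; MeI; then aq NaHCO3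
Reagents that add atoms: Eschenmoser's salt, C=[N+](C)C.[I-]
Why: Regiospecific Mannich reaction at the silyl-enol-ether carbon (C10), then quaternization/elimination, gives the α-methylene ketone (C20 installed); it is used at once to avoid exo→endo isomerization.

Step 5
Reactants: 7
Product: 8 (1S,3R,4R)-3-(TBSOCH2)-4-(hydroxymethyl)-4-methyl-2-methylenecyclohexan-1-ol
Conditions: NaBH4, CeCl3·7H2O, MeOH, −78 → 0 °C
Reagents that add atoms: none
Why: Luche reduction reduces the aldehyde and gives 1,2-reduction of the enone; axial hydride delivery gives the equatorial C1 alcohol, cis to the equatorial C5 CH2OTBS group.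

Step 6
Reactants: 8
Product: 9, the C19-OTBDPS, C1-OTES bis-silyl ether of 8
Conditions: TBDPSCl, imidazole, CH2Cl2, 0 °C; then TESOTf, 2,6-lutidine, −78 °C (one pot)
Reagents that add atoms: TBDPSCl, CC(C)(C)[Si](Cl)(c1ccccc1)c1ccccc1; TESOTf, CC[Si](CC)(CC)OS(=O)(=O)C(F)(F)F
Why: Sequential silylation; the bulky TBDPSCl takes only the primary alcohol, then the secondary allylic alcohol is capped as the TES ether.

Step 7
Reactants: 9
Product: 10, the A-ring spiro-epoxide (1-oxaspiro[2.5]octane; C1 S, C4 R, C5 S by CIP; epoxide carbon either configuration)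
Conditions: mCPBA, NaHCO3, CH2Cl2, 0 °C
Reagents that add atoms: mCPBA, OOC(=O)c1cccc(Cl)c1
Why: Prilezhaev epoxidation of the 1,1-disubstituted exocyclic alkene; the new stereocentre is irrelevant because it becomes a planar radical.

Step 8
Reactants: 11 pent-4-enal; 12 methyl 2-(bromomethyl)acrylate
Product: 13 methyl 4-hydroxy-2-methyleneoct-7-enoate (racemic)
Conditions: Zn, THF/sat. aq NH4Cl, rt
Reagents that add atoms: none
Why: Zinc Barbier allylation (SE2′) of the aldehyde gives the homoallylic alcohol.

Step 9
Reactants: 13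
Product: 14 methyl 5-hydroxycyclohex-1-ene-1-carboxylate (racemic)
Conditions: Grubbs II (3 mol %), CH2Cl2, 40 °C
Reagents that add atoms: none
Why: Ring-closing metathesis of the acrylate and terminal alkene gives the six-membered enoate (ring C) with loss of ethylene.

Step 10
Reactants: 14
Product: 15 methyl 5-(phenylselanyl)cyclohex-1-ene-1-carboxylate (racemic)
Conditions: N-(phenylseleno)phthalimide, n-Bu3P, THF, 0 °C → rt
Reagents that add atoms: N-(phenylseleno)phthalimide, O=C1c2ccccc2C(=O)N1[Se]c1ccccc1
Why: Grieco–Nicolaou Mitsunobu-type selenation installs a radical precursor at C13 that is inert to Ti(III) and to enolates.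

Step 11 (key step)
Reactants: 10; 15 (4 equiv)
Product: 16, the spiro δ-lactone (C20–O–C7(=O)) with new C9–C10 bond; C10 S, C9 R (CIP at this stage, target geometry); C8–H and C13–SePh as mixtures
Conditions: Cp2TiCl2 (2.5 equiv), Mn, 2,4,6-collidine·HCl, THF, rt, slow addition of 10; then DBU, PhMe, 60 °C
Reagents that add atoms: none
Why: Proposed new method: Nugent–RajanBabu Ti(III) homolysis of the epoxide gives the tertiary C10 radical, which adds (Giese) to C9 of the enoate; the resulting α-ester radical is reduced to the Ti enolate and protonated, and DBU epimerizes C8 and closes the lactone. C10 is set by attack anti to the axial C19 group, so C20 ends axial and cis to C19/C6. C9 is set by a lactone-like chair approach with the ester toward the C20–O–Ti arm and the small C9–H facing the congested C4/C5 flank. The closest known reaction is the Ti(III) epoxide/acrylate reductive spirolactonization used for this compound class; here it is extended to a β-substituted cyclic enoate so that ring C and the C9 stereocentre arrive in the same step.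

Step 12
Reactants: 16; 17 propynal
Product: 18, the C8-quaternary aldol adduct (C8 S; 1-hydroxyprop-2-ynyl on C8, cis to H9; C15 epimers)
Conditions: LiHMDS, THF, −78 °C; then 17; AcOH quench at −78 °C
Reagents that add atoms: none
Why: Aldol addition of the lactone enolate; the electrophile enters C8 anti to the adjacent spiro A-ring (C10), cis to H9, which gives the lactone/ring-C fusion of the target.

Step 13
Reactants: 18
Product: 19, the bicyclo[3.2.1]octane allylic alcohol (C13 R; C16=CH2; C15-OH epimers)
Conditions: Bu3SnH, AIBN, PhH, 80 °C, syringe pump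
Reagents that add atoms: none
Why: Stannyl abstraction of PhSe gives the planar C13 radical from both epimers, which undergoes 5-exo-dig cyclization onto the unactivated alkyne on C8 (1,3-diaxial); the vinyl radical is reduced to the exocyclic methylene, and the bridge fixes C13.

Step 14
Reactants: 19
Product: 20, the 16-methylene-15-ketone (enone), still tris-silylated
Conditions: Dess–Martin periodinane, NaHCO3, CH2Cl2, rt
Reagents that add atoms: none
Why: Oxidation of the allylic secondary alcohol converges both C15 epimers to the enone.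

Step 15
Reactants: 20
Product: 21, the 1,6-diacetate 19-OTBDPS ether
Conditions: Ac2O, Cu(OTf)2 (5 mol %), CH2Cl2, rt
Reagents that add atoms: acetic anhydride, CC(=O)OC(C)=O
Why: Lewis-acid-catalysed direct exchange of TES and TBS ethers for acetates; the more robust neopentyl TBDPS ether survives.

Step 16
Reactants: 21
Product: 22 isodojaponin D
Conditions: HF·pyridine, pyridine/THF, 0 °C → rt
Reagents that add atoms: none
Why: Acidic fluoride desilylation frees C19-OH without base-induced acetyl migration or attack on the enone.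

**Compound list**

1 | methyl vinyl ketone | CC(=O)C=C | starting material
2 | allyl alcohol TBS ether | C=CCO[Si](C)(C)C(C)(C)C | starting material (allyl alcohol core, TBS protecting group)
3 | (E)-5-(TBSO)pent-3-en-2-one | CC(=O)/C=C/CO[Si](C)(C)C(C)(C)C | intermediate
4 | (E)-2,5-bis(TBSO)penta-1,3-diene | C=C(O[Si](C)(C)C(C)(C)C)/C=C/CO[Si](C)(C)C(C)(C)C | intermediate
5 | methacrolein | CC(=C)C=O | starting material
6 | (1R,2S)-4-(TBSO)-2-(TBSOCH2)-1-methylcyclohex-3-ene-1-carbaldehyde | CC(C)(C)[Si](C)(C)OC1=C[C@H](CO[Si](C)(C)C(C)(C)C)[C@](C)(C=O)CC1 | intermediate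
7 | (1R,2R)-2-(TBSOCH2)-1-methyl-3-methylene-4-oxocyclohexane-1-carbaldehyde | C=C1C(=O)CC[C@@](C)(C=O)[C@H]1CO[Si](C)(C)C(C)(C)C | intermediate
8 | (1S,3R,4R)-3-(TBSOCH2)-4-(hydroxymethyl)-4-methyl-2-methylenecyclohexan-1-ol | C=C1[C@@H](O)CC[C@@](C)(CO)[C@H]1CO[Si](C)(C)C(C)(C)C | intermediate
9 | C1-OTES, C19-OTBDPS, C6-OTBS methylenecyclohexane | C=C1[C@@H](O[Si](CC)(CC)CC)CC[C@@](C)(CO[Si](c2ccccc2)(c2ccccc2)C(C)(C)C)[C@H]1CO[Si](C)(C)C(C)(C)C | intermediate
10 | A-ring spiro-epoxide (epoxide carbon either configuration) | C1OC12[C@@H](O[Si](CC)(CC)CC)CC[C@@](C)(CO[Si](c3ccccc3)(c3ccccc3)C(C)(C)C)[C@H]2CO[Si](C)(C)C(C)(C)C | intermediate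
11 | pent-4-enal | C=CCCC=O | starting material
12 | methyl 2-(bromomethyl)acrylate | C=C(CBr)C(=O)OC | starting material
13 | methyl 4-hydroxy-2-methyleneoct-7-enoate (racemic) | C=CCCC(O)CC(=C)C(=O)OC | intermediate
14 | methyl 5-hydroxycyclohex-1-ene-1-carboxylate (racemic) | COC(=O)C1=CCCC(O)C1 | intermediate
15 | methyl 5-(phenylselanyl)cyclohex-1-ene-1-carboxylate (racemic) | COC(=O)C1=CCCC([Se]c2ccccc2)C1 | intermediate
16 | spirolactone with ring C (C8-H, C13-SePh mixtures) | c1ccccc1[Se]C1CC[C@H]2[C@]3(COC(=O)C2C1)[C@@H](O[Si](CC)(CC)CC)CC[C@@](C)(CO[Si](c2ccccc2)(c2ccccc2)C(C)(C)C)[C@H]3CO[Si](C)(C)C(C)(C)C | intermediate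
17 | propynal | C#CC=O | starting material
18 | C8 propargylic carbinol (C13, C15 mixtures) | c1ccccc1[Se]C1CC[C@H]2[C@]3(COC(=O)[C@]2(C1)C(O)C#C)[C@@H](O[Si](CC)(CC)CC)CC[C@@](C)(CO[Si](c2ccccc2)(c2ccccc2)C(C)(C)C)[C@H]3CO[Si](C)(C)C(C)(C)C | intermediate
19 | bicyclo[3.2.1]octane 15-ol with 16-methylene (C15 mixture) | C=C1C(O)[C@]23C[C@H]1CC[C@H]2[C@]1(COC3=O)[C@@H](O[Si](CC)(CC)CC)CC[C@@](C)(CO[Si](c2ccccc2)(c2ccccc2)C(C)(C)C)[C@H]1CO[Si](C)(C)C(C)(C)C | intermediate
20 | tris-silylated enone | C=C1C(=O)[C@]23C[C@H]1CC[C@H]2[C@]1(COC3=O)[C@@H](O[Si](CC)(CC)CC)CC[C@@](C)(CO[Si](c2ccccc2)(c2ccccc2)C(C)(C)C)[C@H]1CO[Si](C)(C)C(C)(C)C | intermediate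
21 | 19-O-TBDPS isodojaponin D | C=C1C(=O)[C@]23C[C@H]1CC[C@H]2[C@]1(COC3=O)[C@@H](OC(C)=O)CC[C@@](C)(CO[Si](c2ccccc2)(c2ccccc2)C(C)(C)C)[C@H]1COC(C)=O | intermediate
22 | isodojaponin D | C=C1C(=O)[C@]23C[C@H]1CC[C@H]2[C@]1(COC3=O)[C@@H](OC(C)=O)CC[C@@](C)(CO)[C@H]1COC(C)=O | target

**Totals**

Total steps: 16. Longest linear sequence: 13 (steps 1–7, then 11–16); steps 8–10 are a parallel three-step branch.

**Steps most likely to fail, with fallbacks**

1. Step 11 (Ti(III) fragment coupling). The hindered tertiary radical may add slowly to the β-substituted enoate, and the C9 facial selectivity rests on a model, not on precedent. Fallback: couple epoxide 10 with methyl acrylate instead (unsubstituted β-carbon, known reaction class), dehydrogenate to the C8=C9 unsaturated spirolactone, and build ring C afterwards by an intramolecular SmI2 ketyl addition to C9, so that C9 is set by the lactone ring and not by intermolecular topicity.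
2. Step 3 (asymmetric Diels–Alder). Endo/exo or enantioselectivity with this substituted siloxydiene may be insufficient. Fallback: run the cycloaddition racemically with EtAlCl2, carry the adduct to diol 8, and resolve 8 by lipase-mediated acylation of the primary alcohol.
3. Step 12 (aldol forming the C8 quaternary centre). Enolization may be slow or the adduct may revert by retro-aldol. Fallback: alkylate the enolate irreversibly with propargyl bromide, run the same 5-exo-dig cyclization, and install the C15 ketone late by allylic oxidation (SeO2/t-BuOOH, then Dess–Martin).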